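## Retrosynthetic overview

1. Kanzonol V **23** comes from its chromenol triisopropylsilyl ether **22** by fluoride desilylation.
2. The benzo ring of **22** is opened at bf-C7–C7a and bf-C5–C6 (bf = benzofuran numbering, ch = 2H-chromene numbering), leading back to 2-furoyl diazomethane **19**. The feature used is that the hydroxyl carbon bf-C6 lies between bf-C7–H and the prenylated bf-C5. That is where the carbonyl carbon of a (furan-2-yl)ketene ends up when it closes onto the terminus of a 3-alkenyl group, so connectivity places the prenyl group.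
3. **19** comes from methyl ketone **16** by detrifluoroacetylative diazo transfer, and **16** from C5–H arylation of acetylfuran **8** with bromochromene **15**.
4. **8** comes from 1-(3-bromofuran-2-yl)ethanone **3** and E-dienylboronate **7** (Suzuki); **15** comes from 4-bromoresorcinol **9** by silylation, propargylation and Claisen rearrangement.
5. Ring order: furan (bought), pyran ring of the chromene (step 7), benzo ring of the benzofuran (step 10).

Key step: step 10

Remark on the chemistry: the chromenol oxygen is carried as a triisopropylsilyl ether. It has to survive carbonate in DMA at 100 °C in step 8, and the bulkier silyl chloride should discriminate better between the two hydroxyls of 4-bromoresorcinol. Fluoride still removes it in the last step.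

## Route

Step 1
Reactants: 1 3-bromofuran
Product: 3 1-(3-bromofuran-2-yl)ethan-1-one, via 3-bromo-2-lithiofuran 2 (not isolated)
Conditions: LDA, THF, −78 °C; MeC(O)N(OMe)Me, −78 → 0 °C; aq. NH4Cl
Reagents that add atoms: N-methoxy-N-methylacetamide CC(=O)N(C)OC
Why: Deprotonation of 3-bromofuran by LDA occurs at C2, the position acidified by both the ring oxygen and the adjacent bromine, and Weinreb amide acylation of the aryllithium stops at the ketone because the chelated tetrahedral adduct persists until the quench.

Step 2
Reactants: 4 prenyl bromide (1-bromo-3-methylbut-2-ene); 5 ethynylmagnesium bromide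
Product: 6 5-methylhex-4-en-1-yne
Conditions: CuCl (5 mol%), THF, 0 °C → rt; fractional distillation
Reagents that add atoms: none
Why: Copper-catalysed allyl–alkynyl coupling of the alkynyl Grignard reagent with the primary allylic bromide should take place at the unhindered CH2 carbon and give the skipped enyne, with the Grignard reagent kept in excess to suppress double alkylation of acetylene.

Step 3
Reactants: 6 5-methylhex-4-en-1-yne
Product: 7 4,4,5,5-tetramethyl-2-[(1E)-5-methylhexa-1,4-dien-1-yl]-1,3,2-dioxaborolane
Conditions: HBpin, Cp2Zr(H)Cl (5 mol%), Et3N (10 mol%), neat, 60 °C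
Reagents that add atoms: pinacolborane CC1(C)OBOC1(C)C
Why: Zirconocene-catalysed hydroboration of the terminal alkyne with pinacolborane is a syn, anti-Markovnikov addition that sets the E geometry of the new alkene and leaves the trisubstituted alkene untouched.

Step 4
Reactants: 3 1-(3-bromofuran-2-yl)ethan-1-one; 7 E-dienyl pinacol boronate
Product: 8 1-{3-[(1E)-5-methylhexa-1,4-dien-1-yl]furan-2-yl}ethan-1-one
Conditions: PdCl2(dppf) (3 mol%), K2CO3, 1,4-dioxane/H2O, 70 °C
Reagents that add atoms: none
Why: Suzuki–Miyaura coupling of the bromide, which the ortho acyl group activates for oxidative addition to zerovalent palladium, with the alkenylboronate proceeds with retention of the E geometry under carbonate conditions too mild to move the skipped diene into conjugation.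

Step 5
Reactants: 9 4-bromoresorcinol
Product: 10 2-bromo-5-(triisopropylsilyloxy)phenol
Conditions: TIPSCl (1.0 equiv), imidazole, CH2Cl2, −20 → 0 °C
Reagents that add atoms: chlorotriisopropylsilane CC(C)[Si](Cl)(C(C)C)C(C)C
Why: Silylation with the bulky chloride as limiting reagent at low temperature should select the unhindered hydroxyl para to bromine over the hydroxyl flanked by bromine, and the regioisomeric and bis-silylated ethers are separable by chromatography.

Step 6
Reactants: 10 2-bromo-5-(triisopropylsilyloxy)phenol; 11 3-chloro-3-methylbut-1-yne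
Product: 12 {4-bromo-3-[(2-methylbut-3-yn-2-yl)oxy]phenoxy}tri(propan-2-yl)silane
Conditions: DBU, CuCl2 (1 mol%), MeCN, 0 °C
Reagents that add atoms: none
Why: Copper-catalysed O-propargylation of the phenol with the tertiary propargylic chloride and DBU (a Godfrey-type etherification) tolerates hindered, acidic ortho-halophenols and does not disturb the aryl silyl ether.

Step 7
Reactants: 12 aryl 1,1-dimethylpropargyl ether
Product: 15 8-bromo-2,2-dimethyl-5-(triisopropylsilyloxy)-2H-chromene, via allenylphenol 13 (not isolated), via ortho-quinone methide 14 (not isolated)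
Conditions: o-xylene, 140 °C
Reagents that add atoms: none
Why: The aromatic propargyl Claisen rearrangement can deliver the propargyl terminus only to the one free ortho carbon (between the two oxygens, since the other ortho position carries bromine), and enolisation to 13, 1,5-hydrogen shift to 14 and oxa-6π electrocyclisation then close the 2,2-dimethyl-2H-pyran ring.

Step 8
Reactants: 8 1-{3-[(1E)-5-methylhexa-1,4-dien-1-yl]furan-2-yl}ethan-1-one; 15 8-bromo-2,2-dimethyl-5-(triisopropylsilyloxy)-2H-chromene
Product: 16 1-{5-[2,2-dimethyl-5-(triisopropylsilyloxy)-2H-chromen-8-yl]-3-[(1E)-5-methylhexa-1,4-dien-1-yl]furan-2-yl}ethan-1-one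
Conditions: Pd(OAc)2 (5 mol%), PCy3·HBF4 (10 mol%), PivOH (30 mol%), K2CO3, DMA, 100 °C
Reagents that add atoms: none
Why: Palladium-catalysed direct C–H arylation by pivalate-assisted concerted metalation–deprotonation takes place at furan C5, the only free α position and the one activated by the 2-acyl group, while the triisopropylsilyl ether should withstand carbonate in DMA.

Step 9
Reactants: 16 aryl-dienyl 2-acetylfuran
Product: 19 2-diazo-1-{5-[2,2-dimethyl-5-(triisopropylsilyloxy)-2H-chromen-8-yl]-3-[(1E)-5-methylhexa-1,4-dien-1-yl]furan-2-yl}ethan-1-one, via lithium enolate 17 (not isolated), via trifluoroacetyl diketone 18 (not isolated)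
Conditions: LiHMDS, THF, −78 °C; CF3CO2CH2CF3; cold 5% HCl wash; MsN3, Et3N, H2O, MeCN, rt
Reagents that add atoms: methanesulfonyl azide CS(=O)(=O)N=[N+]=[N-] (the two diazo nitrogens); 2,2,2-trifluoroethyl trifluoroacetate O=C(OCC(F)(F)F)C(F)(F)F (trifluoroacetyl group of 18 only)
Why: Detrifluoroacetylative diazo transfer (kinetic enolate trifluoroacetylation, then Regitz transfer from the sulfonyl azide and retro-Claisen loss of the trifluoroacetyl group) converts the methyl ketone into the diazomethyl ketone without hydroxide, acid chloride or diazomethane, each of which would endanger the aryl silyl ether, the chromene or the skipped diene.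

Step 10
Reactants: 19 2-furoyl diazomethane
Product: 22 2-[2,2-dimethyl-5-(triisopropylsilyloxy)-2H-chromen-8-yl]-5-(3-methylbut-2-en-1-yl)-1-benzofuran-6-ol, via furan-2-yl ketene 20 (not isolated), via cyclohexadienone 21 (not isolated)
Conditions: hν (405 nm), degassed dry ClCH2CH2Cl (0.01 M), rt; then 60 °C
Reagents that add atoms: none
Why: Excitation of the s-cis diazoketone expels nitrogen with concerted 1,2-shift of the furan-2-yl group from the carbonyl carbon to the diazo carbon (Wolff rearrangement), which forms bf-C7–C7a and gives ketene 20. The ketene C=C, the furan C2=C3 bond and the side-chain alkene then form a 1,3,5-hexatriene whose thermal disrotatory 6π electrocyclisation joins the ketene carbonyl carbon to the alkene terminus (bf-C5–C6) and closes the six-membered carbocycle as dienone 21, and enolisation restores the furan and releases the bf-C6 phenol. The closest known reaction type is the photochemical Wolff rearrangement of unsaturated, aryl and heteroaryl diazomethyl ketones to dienylketenes followed by their 6π closure to phenols, the final stage of ketene-based aromatic annulation. No stereocentre remains, because the sp3 bf-C5 of 21 is lost on aromatisation, so both alkene geometries converge on 22 should light scramble the E-alkene. The selectivity needed is 1,2-shift over carbene addition to the nearby alkenes or insertion into the doubly allylic C–H bonds; metal-free photolysis of the s-cis conformer, in which the migrating furyl group lies anti to the departing nitrogen, favours the concerted shift, and high dilution in a dry non-nucleophilic solvent keeps the ketene for the intramolecular closure. Regiochemistry needs no control, since the prenyl-bearing alkene carbon is the only terminus within reach of the ketene carbon and the prenyl group must therefore end on bf-C5 next to the hydroxyl.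

Step 11
Reactants: 22 Kanzonol V chromenol triisopropylsilyl ether
Product: 23 Kanzonol V, 2-(5-hydroxy-2,2-dimethyl-2H-chromen-8-yl)-5-(3-methylbut-2-en-1-yl)-1-benzofuran-6-ol
Conditions: TBAF, AcOH, THF, 0 °C, argon
Reagents that add atoms: none
Why: Fluoride cleaves the aryl silicon–oxygen bond rapidly at 0 °C (fluoride-mediated desilylation), and acetic acid buffering keeps the two electron-rich phenols protonated so that neither the prenyl group nor the chromene is touched.

## Compound list

1 | 3-bromofuran | Brc1ccoc1 | starting material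
2 | 3-bromo-2-lithiofuran | [Li]c1occc1Br | intermediate
3 | 1-(3-bromofuran-2-yl)ethan-1-one | CC(=O)c1occc1Br | intermediate
4 | prenyl bromide (1-bromo-3-methylbut-2-ene) | CC(C)=CCBr | starting material
5 | ethynylmagnesium bromide | C#C[Mg]Br | starting material
6 | 5-methylhex-4-en-1-yne | CC(C)=CCC#C | intermediate
7 | 4,4,5,5-tetramethyl-2-[(1E)-5-methylhexa-1,4-dien-1-yl]-1,3,2-dioxaborolane | CC(C)=CC/C=C/B1OC(C)(C)C(C)(C)O1 | intermediate
8 | 1-{3-[(1E)-5-methylhexa-1,4-dien-1-yl]furan-2-yl}ethan-1-one | CC(=O)c1occc1/C=C/CC=C(C)C | intermediate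
9 | 4-bromoresorcinol (4-bromobenzene-1,3-diol) | Oc1ccc(Br)c(O)c1 | starting material
10 | 2-bromo-5-(triisopropylsilyloxy)phenol | Oc1cc(O[Si](C(C)C)(C(C)C)C(C)C)ccc1Br | intermediate
11 | 3-chloro-3-methylbut-1-yne | CC(C)(Cl)C#C | starting material
12 | {4-bromo-3-[(2-methylbut-3-yn-2-yl)oxy]phenoxy}tri(propan-2-yl)silane | C#CC(C)(C)Oc1cc(O[Si](C(C)C)(C(C)C)C(C)C)ccc1Br | intermediate
13 | 6-bromo-2-(3-methylbuta-1,2-dien-1-yl)-3-(triisopropylsilyloxy)phenol | CC(C)=C=Cc1c(O)c(Br)ccc1O[Si](C(C)C)(C(C)C)C(C)C | intermediate
14 | 2-bromo-6-(3-methylbut-2-en-1-ylidene)-5-(triisopropylsilyloxy)cyclohexa-2,4-dien-1-one | CC(C)=CC=C1C(=O)C(Br)=CC=C1O[Si](C(C)C)(C(C)C)C(C)C | intermediate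
15 | 8-bromo-2,2-dimethyl-5-(triisopropylsilyloxy)-2H-chromene | Brc1ccc(O[Si](C(C)C)(C(C)C)C(C)C)c2C=CC(C)(C)Oc12 | intermediate
16 | 1-{5-[2,2-dimethyl-5-(triisopropylsilyloxy)-2H-chromen-8-yl]-3-[(1E)-5-methylhexa-1,4-dien-1-yl]furan-2-yl}ethan-1-one | CC(=O)c1oc(-c2ccc(O[Si](C(C)C)(C(C)C)C(C)C)c3c2OC(C)(C)C=C3)cc1/C=C/CC=C(C)C | intermediate
17 | lithium enolate of 16 (O-lithio 1-arylethen-1-olate at the acetyl group) | [Li]OC(=C)c1oc(-c2ccc(O[Si](C(C)C)(C(C)C)C(C)C)c3c2OC(C)(C)C=C3)cc1/C=C/CC=C(C)C | intermediate
18 | 4,4,4-trifluoro-1-{5-[2,2-dimethyl-5-(triisopropylsilyloxy)-2H-chromen-8-yl]-3-[(1E)-5-methylhexa-1,4-dien-1-yl]furan-2-yl}butane-1,3-dione | O=C(CC(=O)C(F)(F)F)c1oc(-c2ccc(O[Si](C(C)C)(C(C)C)C(C)C)c3c2OC(C)(C)C=C3)cc1/C=C/CC=C(C)C | intermediate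
19 | 2-diazo-1-{5-[2,2-dimethyl-5-(triisopropylsilyloxy)-2H-chromen-8-yl]-3-[(1E)-5-methylhexa-1,4-dien-1-yl]furan-2-yl}ethan-1-one | [N-]=[N+]=CC(=O)c1oc(-c2ccc(O[Si](C(C)C)(C(C)C)C(C)C)c3c2OC(C)(C)C=C3)cc1/C=C/CC=C(C)C | intermediate
20 | 2-{5-[2,2-dimethyl-5-(triisopropylsilyloxy)-2H-chromen-8-yl]-3-[(1E)-5-methylhexa-1,4-dien-1-yl]furan-2-yl}ethen-1-one (ketene) | O=C=Cc1oc(-c2ccc(O[Si](C(C)C)(C(C)C)C(C)C)c3c2OC(C)(C)C=C3)cc1/C=C/CC=C(C)C | intermediate
21 | 2-[2,2-dimethyl-5-(triisopropylsilyloxy)-2H-chromen-8-yl]-5-(3-methylbut-2-en-1-yl)-1-benzofuran-6(5H)-one (racemic at C5, transient) | O=C1C=C2OC(-c3ccc(O[Si](C(C)C)(C(C)C)C(C)C)c4c3OC(C)(C)C=C4)=CC2=CC1CC=C(C)C | intermediate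
22 | 2-[2,2-dimethyl-5-(triisopropylsilyloxy)-2H-chromen-8-yl]-5-(3-methylbut-2-en-1-yl)-1-benzofuran-6-ol | CC(C)=CCc1cc2cc(-c3ccc(O[Si](C(C)C)(C(C)C)C(C)C)c4c3OC(C)(C)C=C4)oc2cc1O | intermediate
23 | Kanzonol V, 2-(5-hydroxy-2,2-dimethyl-2H-chromen-8-yl)-5-(3-methylbut-2-en-1-yl)-1-benzofuran-6-ol | CC(C)=CCc1cc2cc(-c3ccc(O)c4c3OC(C)(C)C=C4)oc2cc1O | target

## Step count and risks

Total step count: 11.
Longest linear sequence: 7 steps (steps 5, 6, 7, 8, 9, 10, 11 from 4-bromoresorcinol; equally steps 2, 3, 4, 8, 9, 10, 11 from prenyl bromide).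

Steps most likely to fail:

**Step 10 (Wolff rearrangement and 6π closure).** After loss of nitrogen the carbene may add to the adjacent side-chain alkene or insert into the doubly allylic C–H bonds instead of undergoing the 1,2-shift. The ketene may also be captured intermolecularly (by water or by the phenol already formed) before it closes, and light may degrade the chromene. The fallback builds the benzofuran the classical way, with ring positions fixed by two different halogens. It sets out from bromochromene 15 and 4-bromoresorcinol 9 and comes back at 22. Sonogashira coupling of 15 with trimethylsilylacetylene (PdCl2(PPh3)2, CuI, Et3N, 70 °C) should give {[2,2-dimethyl-5-(triisopropylsilyloxy)-2H-chromen-8-yl]ethynyl}trimethylsilane F1. K2CO3 in MeOH at 0 °C should then free 8-ethynyl-2,2-dimethyl-5-(triisopropylsilyloxy)-2H-chromene F2, the C–Si bond being cleaved much faster than the aryl silyl ether. Iodination of 9 with N-iodosuccinimide in MeCN at 0 °C should go to the free position para to one hydroxyl and ortho to the other and give 4-bromo-6-iodobenzene-1,3-diol F3. Sonogashira coupling of F2 at the C–I bond of F3 (PdCl2(PPh3)2, CuI, Et3N, DMF, 60 °C), with 5-endo-dig closure of the ortho-hydroxy diarylalkyne in the same flask, should give 5-bromo-2-[2,2-dimethyl-5-(triisopropylsilyloxy)-2H-chromen-8-yl]-1-benzofuran-6-ol F4. Stille coupling of F4 with tributyl(3-methylbut-2-en-1-yl)stannane (Pd(PPh3)4, DMF, 90 °C) should then place the prenyl group on bf-C5 and give 22.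

**Step 8 (direct C–H arylation).** Oxidative addition of the hindered, electron-rich aryl bromide may be slow. Heck-type insertion into the side-chain alkenes, double-bond migration through palladium hydrides, or loss of the silyl group to carbonate could then take over. The fallback reverses the polarity at furan C5 and uses a cross-coupling that runs at lower temperature. It sets out from 8 and comes back at 16. Iridium-catalysed C–H borylation of 8 ([Ir(OMe)(cod)]2, 4,4'-di-tert-butyl-2,2'-bipyridine, B2pin2, THF, 50 °C) should take place at the unhindered α position and give 1-{3-[(1E)-5-methylhexa-1,4-dien-1-yl]-5-(4,4,5,5-tetramethyl-1,3,2-dioxaborolan-2-yl)furan-2-yl}ethan-1-one F5. Suzuki–Miyaura coupling of F5 with 15 (Pd(OAc)2, SPhos, K3PO4, toluene/H2O, 70 °C) should then give 16.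

**Step 5 (mono-silylation).** Discrimination between the two hydroxyl groups may be insufficient and over-silylation may occur, so that the wrong oxygen later becomes the pyran oxygen. The fallback buys the oxygen differentiation and exchanges the protecting group after the chromene is made. It sets out from propargyl chloride 11 together with commercial 2-bromo-5-methoxyphenol F6, which takes the place of 9 and 10, and comes back at 15. Etherification of F6 with 11 (DBU, CuCl2, MeCN, 0 °C) should give 1-bromo-4-methoxy-2-[(2-methylbut-3-yn-2-yl)oxy]benzene F7. Claisen rearrangement and ring closure in o-xylene at 140 °C should give 8-bromo-5-methoxy-2,2-dimethyl-2H-chromene F8. Thiolate demethylation (NaSEt, DMF, 120 °C) should give 8-bromo-2,2-dimethyl-2H-chromen-5-ol F9, and silylation of F9 (TIPSCl, imidazole, DMF, rt) should give 15.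

Further compounds
F1 | step 10 | {[2,2-dimethyl-5-(triisopropylsilyloxy)-2H-chromen-8-yl]ethynyl}trimethylsilane | C[Si](C)(C)C#Cc1ccc(O[Si](C(C)C)(C(C)C)C(C)C)c2C=CC(C)(C)Oc12
F2 | step 10 | 8-ethynyl-2,2-dimethyl-5-(triisopropylsilyloxy)-2H-chromene | C#Cc1ccc(O[Si](C(C)C)(C(C)C)C(C)C)c2C=CC(C)(C)Oc12
F3 | step 10 | 4-bromo-6-iodobenzene-1,3-diol | Oc1cc(O)c(I)cc1Br
F4 | step 10 | 5-bromo-2-[2,2-dimethyl-5-(triisopropylsilyloxy)-2H-chromen-8-yl]-1-benzofuran-6-ol | Oc1cc2oc(-c3ccc(O[Si](C(C)C)(C(C)C)C(C)C)c4c3OC(C)(C)C=C4)cc2cc1Br
F5 | step 8 | 1-{3-[(1E)-5-methylhexa-1,4-dien-1-yl]-5-(4,4,5,5-tetramethyl-1,3,2-dioxaborolan-2-yl)furan-2-yl}ethan-1-one | CC(=O)c1oc(B2OC(C)(C)C(C)(C)O2)cc1/C=C/CC=C(C)C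
F6 | step 5 | 2-bromo-5-methoxyphenol | COc1ccc(Br)c(O)c1
F7 | step 5 | 1-bromo-4-methoxy-2-[(2-methylbut-3-yn-2-yl)oxy]benzene | COc1ccc(Br)c(OC(C)(C)C#C)c1
F8 | step 5 | 8-bromo-5-methoxy-2,2-dimethyl-2H-chromene | COc1ccc(Br)c2OC(C)(C)C=Cc12
F9 | step 5 | 8-bromo-2,2-dimethyl-2H-chromen-5-ol | Oc1ccc(Br)c2OC(C)(C)C=Cc12
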